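## Retrosynthetic overview

1. The spiro-oxirane is made last, by epoxidation of the exocyclic C=C of a cis-2-aryl-4-arylmethyl-3-methylideneoxolane from the face away from both substituents; only unmasking of the two phenols follows.
2. The oxolane is closed by reductive etherification of a γ-hydroxy α-methylene aryl ketone. That ketone comes from an (R)-β-arylmethyl-γ-butyrolactone by aryllithium addition and Mannich methylenation.
3. Key disconnection: the γ-butyrolactone is the ring-expanded form of a prochiral 3-(arylmethyl)cyclobutanone. A desymmetrising Baeyer–Villiger 1,2-shift sets the one stereocentre that later controls the other two.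
4. The cyclobutanone comes from Friedel–Crafts acylation of 2-methoxyphenyl pivalate with 3-oxocyclobutanecarboxylic acid, then benzylic deoxygenation; both arenes come from catechol via guaiacol.
5. Ring order: cyclobutanone (bought) → γ-lactone (ring expansion) → oxolane (reductive closure) → oxirane.

Assumption: small transfer reagents (MeI, PivCl, NBS, TBSCl, paraformaldehyde, H2O2, mCPBA) are listed as reagents and not numbered; the target configuration read from the SMILES is (3S,4S,7S).

## Route

Step 1
Reactants: 1 catechol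
Product: 2 guaiacol (2-methoxyphenol)
Conditions: MeI (1.0 equiv), K2CO3 (1.0 equiv), acetone, reflux; distillation
Reagents that add atoms: methyl iodide CI
Why: Williamson mono-O-methylation of one of two equivalent hydroxyls; the mono-ether is separated from neutral veratrole and from unreacted catechol.

Step 2
Reactants: 2 guaiacol
Product: 3 2-methoxyphenyl pivalate
Conditions: PivCl, Et3N, DMAP (cat.), CH2Cl2, 0 °C → rt
Reagents that add atoms: pivaloyl chloride CC(C)(C)C(=O)Cl
Why: DMAP-catalysed O-acylation; the hindered, non-enolisable ester protects the phenol and makes its oxygen a weaker donor than OMe, so the next electrophilic substitution goes para to OMe.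

Step 3
Reactants: 3 2-methoxyphenyl pivalate; 4 3-oxocyclobutane-1-carboxylic acid
Product: 6 2-methoxy-5-(3-oxocyclobutane-1-carbonyl)phenyl pivalate, via acid chloride 5 (not isolated)
Conditions: 4, (COCl)2, DMF (cat.), CH2Cl2, rt; then 3, AlCl3 (2.5 equiv), CH2Cl2, 0 °C → rt
Reagents that add atoms: none
Why: Friedel–Crafts acylation; the acylium ion attacks the position para to OMe (meta to the pivaloyloxy group), giving the 4-methoxy-3-pivaloyloxyphenyl ketone.

Step 4
Reactants: 6 2-methoxy-5-(3-oxocyclobutane-1-carbonyl)phenyl pivalate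
Product: 7 2-methoxy-5-[(3-oxocyclobutyl)methyl]phenyl pivalate
Conditions: H2 (3 atm), Pd/C (10 wt%), AcOH, H2SO4 (cat.), rt
Reagents that add atoms: none
Why: Catalytic hydrogenolysis of the p-methoxyaryl ketone to CH2 through the benzylic alcohol; the unconjugated cyclobutanone and the aryl ester are not reduced on palladium.

Step 5
Reactants: 7 2-methoxy-5-[(3-oxocyclobutyl)methyl]phenyl pivalate
Product: 8 2-methoxy-5-{[(3R)-5-oxooxolan-3-yl]methyl}phenyl pivalate
Conditions: 35% aq. H2O2 (1.5 equiv), confined chiral imidodiphosphoric acid [two 3,3′-bis(2,4,6-triethylphenyl)-BINOL units bridged by P(=O)–NH–P(=O)] (5 mol%, antipode giving R), CHCl3, −40 °C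
Reagents that add atoms: hydrogen peroxide OO
Why: Proposed new method: a confined imidodiphosphoric acid is used for a hydrogen-peroxide Baeyer–Villiger desymmetrisation of a 3-(arylmethyl)cyclobutanone; the acid hydrogen-bonds the carbonyl and H2O2, the Criegee adduct forms inside the chiral pocket, and only one of the two enantiotopic ring CH2 groups can lie antiperiplanar to the O–O bond while the arylmethyl arm points out of the pocket, so its 1,2-shift (ring expansion driven by release of four-ring strain) gives the (R)-lactone; the closest known reaction is the chiral BINOL-phosphoric-acid-catalysed H2O2 Baeyer–Villiger oxidation of 3-substituted cyclobutanones, which is less selective for flexible 3-benzyl groups.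

Step 6
Reactants: 2 guaiacol
Product: 10 (4-bromo-2-methoxyphenoxy)(tert-butyl)dimethylsilane, via 4-bromo-2-methoxyphenol 9 (not isolated)
Conditions: NBS (1.0 equiv), MeCN, 0 °C → rt; then imidazole (2.5 equiv), TBSCl (1.2 equiv), rt
Reagents that add atoms: N-bromosuccinimide O=C1CCC(=O)N1Br; tert-butyldimethylsilyl chloride CC(C)(C)[Si](C)(C)Cl
Why: Electrophilic aromatic bromination of the free phenol goes para to OH, and silyl ether formation in the same flask masks the phenol for the lithiation.

Step 7
Reactants: 8 2-methoxy-5-{[(3R)-5-oxooxolan-3-yl]methyl}phenyl pivalate; 10 (4-bromo-2-methoxyphenoxy)(tert-butyl)dimethylsilane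
Product: 12 5-[(2R)-4-[4-(tert-butyldimethylsilyloxy)-3-methoxyphenyl]-2-(hydroxymethyl)-4-oxobutyl]-2-methoxyphenyl pivalate, via aryllithium 11 (not isolated)
Conditions: 10, n-BuLi (1.05 equiv), THF, −78 °C; then 8 (0.9 equiv), −78 °C; aq. NH4Cl
Reagents that add atoms: none
Why: Bromine–lithium exchange, then 1,2-addition of the aryllithium to the lactone carbonyl; the lithium lactolate is stable at −78 °C, so only one aryl adds, the hindered pivalate is spared and the stereocentre is untouched.

Step 8
Reactants: 12 5-[(2R)-4-[4-(tert-butyldimethylsilyloxy)-3-methoxyphenyl]-2-(hydroxymethyl)-4-oxobutyl]-2-methoxyphenyl pivalate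
Product: 13 5-[(2R)-4-[4-(tert-butyldimethylsilyloxy)-3-methoxyphenyl]-2-(hydroxymethyl)-3-methylidene-4-oxobutyl]-2-methoxyphenyl pivalate
Conditions: (CH2O)n (3 equiv), iPr2NH·CF3CO2H (1 equiv), CF3CO2H (10 mol%), THF, 65 °C
Reagents that add atoms: formaldehyde (as paraformaldehyde) C=O
Why: Mannich condensation–elimination (direct α-methylenation) at the only enolisable α-CH2 of the aryl ketone; the weakly acidic medium leaves the adjacent stereocentre and both phenol protecting groups intact.

Step 9
Reactants: 13 5-[(2R)-4-[4-(tert-butyldimethylsilyloxy)-3-methoxyphenyl]-2-(hydroxymethyl)-3-methylidene-4-oxobutyl]-2-methoxyphenyl pivalate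
Product: 14 5-{[(3R,5R)-5-[4-(tert-butyldimethylsilyloxy)-3-methoxyphenyl]-4-methylideneoxolan-3-yl]methyl}-2-methoxyphenyl pivalate
Conditions: Et3SiH (3 equiv), BF3·OEt2 (1.5 equiv), CH2Cl2, −78 → −40 °C
Reagents that add atoms: none
Why: Kishi-type ionic hydrogenation: the hydroxy ketone closes to its hemiketal, BF3 ionises it to the 2-aryl-3-methylideneoxolan-1-ium ion, and Et3SiH delivers hydride to the O-bearing carbon from the face opposite the arylmethyl group, setting the benzylic centre with aryl and arylmethyl cis.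

Step 10
Reactants: 14 5-{[(3R,5R)-5-[4-(tert-butyldimethylsilyloxy)-3-methoxyphenyl]-4-methylideneoxolan-3-yl]methyl}-2-methoxyphenyl pivalate
Product: 15 5-{[(3S,4S,7S)-4-[4-(tert-butyldimethylsilyloxy)-3-methoxyphenyl]-1,5-dioxaspiro[2.4]heptan-7-yl]methyl}-2-methoxyphenyl pivalate
Conditions: mCPBA (1.2 equiv), NaHCO3, CH2Cl2, 0 °C
Reagents that add atoms: 3-chloroperoxybenzoic acid OOC(=O)c1cccc(Cl)c1
Why: Prilezhaev epoxidation of the 1,1-disubstituted alkene; aryl and arylmethyl flank the alkene on the same face, so oxygen is delivered to the opposite face and the spiro centre forms with O trans to both.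

Step 11
Reactants: 15 5-{[(3S,4S,7S)-4-[4-(tert-butyldimethylsilyloxy)-3-methoxyphenyl]-1,5-dioxaspiro[2.4]heptan-7-yl]methyl}-2-methoxyphenyl pivalate
Product: 16 (3S,4S,7S)-4-(4-hydroxy-3-methoxyphenyl)-7-[(3-hydroxy-4-methoxyphenyl)methyl]-1,5-dioxaspiro[2.4]heptane
Conditions: K2CO3, MeOH, rt → 40 °C
Reagents that add atoms: none
Why: Base-mediated methanolysis (transesterification of the aryl pivalate, cleavage of the aryl silyl ether) frees both phenols under conditions too mild to open the hindered spiro-epoxide or touch the stereocentres.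

## Compound list

1 | catechol (benzene-1,2-diol) | Oc1ccccc1O | starting material
2 | guaiacol (2-methoxyphenol) | COc1ccccc1O | intermediate
3 | 2-methoxyphenyl pivalate | COc1ccccc1OC(=O)C(C)(C)C | intermediate
4 | 3-oxocyclobutane-1-carboxylic acid | O=C1CC(C1)C(=O)O | starting material
5 | 3-oxocyclobutane-1-carbonyl chloride | O=C1CC(C1)C(=O)Cl | intermediate
6 | 2-methoxy-5-(3-oxocyclobutane-1-carbonyl)phenyl pivalate | COc1ccc(cc1OC(=O)C(C)(C)C)C(=O)C1CC(=O)C1 | intermediate
7 | 2-methoxy-5-[(3-oxocyclobutyl)methyl]phenyl pivalate | COc1ccc(CC2CC(=O)C2)cc1OC(=O)C(C)(C)C | intermediate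
8 | 2-methoxy-5-{[(3R)-5-oxooxolan-3-yl]methyl}phenyl pivalate | O=C1C[C@@H](Cc2ccc(OC)c(OC(=O)C(C)(C)C)c2)CO1 | intermediate
9 | 4-bromo-2-methoxyphenol | COc1cc(Br)ccc1O | intermediate
10 | (4-bromo-2-methoxyphenoxy)(tert-butyl)dimethylsilane | COc1cc(Br)ccc1O[Si](C)(C)C(C)(C)C | intermediate
11 | [4-(tert-butyldimethylsilyloxy)-3-methoxyphenyl]lithium | [Li]c1ccc(O[Si](C)(C)C(C)(C)C)c(OC)c1 | intermediate
12 | 5-[(2R)-4-[4-(tert-butyldimethylsilyloxy)-3-methoxyphenyl]-2-(hydroxymethyl)-4-oxobutyl]-2-methoxyphenyl pivalate (open form of the lactol) | O=C(C[C@H](CO)Cc1ccc(OC)c(OC(=O)C(C)(C)C)c1)c1ccc(O[Si](C)(C)C(C)(C)C)c(OC)c1 | intermediate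
13 | 5-[(2R)-4-[4-(tert-butyldimethylsilyloxy)-3-methoxyphenyl]-2-(hydroxymethyl)-3-methylidene-4-oxobutyl]-2-methoxyphenyl pivalate (in equilibrium with its cyclic hemiketal) | C=C(C(=O)c1ccc(O[Si](C)(C)C(C)(C)C)c(OC)c1)[C@H](CO)Cc1ccc(OC)c(OC(=O)C(C)(C)C)c1 | intermediate
14 | 5-{[(3R,5R)-5-[4-(tert-butyldimethylsilyloxy)-3-methoxyphenyl]-4-methylideneoxolan-3-yl]methyl}-2-methoxyphenyl pivalate (aryl and arylmethyl cis) | C=C1[C@@H](Cc2ccc(OC)c(OC(=O)C(C)(C)C)c2)CO[C@H]1c1ccc(O[Si](C)(C)C(C)(C)C)c(OC)c1 | intermediate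
15 | 5-{[(3S,4S,7S)-4-[4-(tert-butyldimethylsilyloxy)-3-methoxyphenyl]-1,5-dioxaspiro[2.4]heptan-7-yl]methyl}-2-methoxyphenyl pivalate | COc1ccc(C[C@H]2CO[C@@H](c3ccc(O[Si](C)(C)C(C)(C)C)c(OC)c3)[C@@]23CO3)cc1OC(=O)C(C)(C)C | intermediate
16 | (3S,4S,7S)-4-(4-hydroxy-3-methoxyphenyl)-7-[(3-hydroxy-4-methoxyphenyl)methyl]-1,5-dioxaspiro[2.4]heptane | COc1ccc(C[C@H]2CO[C@@H](c3ccc(O)c(OC)c3)[C@@]23CO3)cc1O | target

## Step count and risks

Total steps: 11. Longest linear sequence: 10 (steps 1–5, then 7–11); step 6 is the side branch.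

The three steps most likely to fail:

**Step 5 (the proposed new method).** The pocket may not discriminate the flexible arylmethyl arm (low ee), or the acid may be slow with aqueous H2O2. The fallback uses known chemistry, sets out from 7 and comes back at 8. Oxidation of 7 with mCPBA (ordinary Baeyer–Villiger) gives the racemic lactone F1. LDA and PhSeBr give the trans α-phenylselanyl lactone F2, and H2O2 oxidation with syn-elimination gives the butenolide F3. Asymmetric hydrogenation of this β-substituted butenolide with Ru(OAc)2[(S)-BINAP] or its antipode (the one giving R) under H2 returns 8. The stereocentre is then set by hydrogenation, not by the migration step.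

**Step 8.** The electron-rich aryl ketone may enolise slowly, and the new C=C may migrate into the chain and erase the adjacent stereocentre. The fallback reverses the order of the two C–C bond formations; it sets out from 8 (and 10) and comes back at 13. LDA and then Me2N=CH2+ I− convert 8 into the trans Mannich base F4. MeI gives the methiodide F5, which loses trimethylamine with aqueous NaHCO3 to give the α-methylene lactone F6. The aryllithium 11 is transmetallated with CeCl3 to the arylcerium dichloride F7, which adds 1,2 to the lactone carbonyl of F6 at −78 °C; aqueous NH4Cl work-up gives 13.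

**Step 9.** Hydride may add at the exocyclic CH2 (1,4), the electron-rich benzylic C–O bond may be hydrogenolysed, or the cis selectivity from the remote arylmethyl group may be too low. The fallback sets the benzylic centre by reagent control and closes the ring by SN2; it sets out from 13 and comes back at 14. CBS reduction (2-methyl-CBS-oxazaborolidine, antipode giving the 4R carbinol, BH3·SMe2, THF, −30 °C) reduces the enone 1,2 to the diol F8. TsCl, Et3N and DMAP (cat.) sulfonylate only the primary alcohol to give the primary tosylate F9. NaH in THF then closes the oxolane by intramolecular Williamson etherification with retention at the benzylic carbon, giving 14.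

## Further compounds

F1 | step 5 | racemic 2-methoxy-5-[(5-oxooxolan-3-yl)methyl]phenyl pivalate | O=C1CC(Cc2ccc(OC)c(OC(=O)C(C)(C)C)c2)CO1
F2 | step 5 | 2-methoxy-5-{[5-oxo-4-(phenylselanyl)oxolan-3-yl]methyl}phenyl pivalate (racemic, trans) | O=C1OCC(Cc2ccc(OC)c(OC(=O)C(C)(C)C)c2)C1[Se]c1ccccc1
F3 | step 5 | 2-methoxy-5-[(5-oxo-2,5-dihydrofuran-3-yl)methyl]phenyl pivalate | O=C1C=C(Cc2ccc(OC)c(OC(=O)C(C)(C)C)c2)CO1
F4 | step 8 | 5-{[(3R,4S)-4-[(dimethylamino)methyl]-5-oxooxolan-3-yl]methyl}-2-methoxyphenyl pivalate | O=C1[C@H](CN(C)C)[C@@H](Cc2ccc(OC)c(OC(=O)C(C)(C)C)c2)CO1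
F5 | step 8 | {[(3S,4R)-4-{[4-methoxy-3-(pivaloyloxy)phenyl]methyl}-2-oxooxolan-3-yl]methyl}trimethylammonium iodide | O=C1[C@H](C[N+](C)(C)C)[C@@H](Cc2ccc(OC)c(OC(=O)C(C)(C)C)c2)CO1.[I-]
F6 | step 8 | 2-methoxy-5-{[(3R)-4-methylidene-5-oxooxolan-3-yl]methyl}phenyl pivalate | O=C1C(=C)[C@@H](Cc2ccc(OC)c(OC(=O)C(C)(C)C)c2)CO1
F7 | step 8 | [4-(tert-butyldimethylsilyloxy)-3-methoxyphenyl]cerium dichloride | Cl[Ce](Cl)c1ccc(O[Si](C)(C)C(C)(C)C)c(OC)c1
F8 | step 9 | 5-[(2R,4R)-4-[4-(tert-butyldimethylsilyloxy)-3-methoxyphenyl]-4-hydroxy-2-(hydroxymethyl)-3-methylidenebutyl]-2-methoxyphenyl pivalate | O[C@@H](c1ccc(O[Si](C)(C)C(C)(C)C)c(OC)c1)C(=C)[C@H](CO)Cc1ccc(OC)c(OC(=O)C(C)(C)C)c1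
F9 | step 9 | 5-[(2R,4R)-4-[4-(tert-butyldimethylsilyloxy)-3-methoxyphenyl]-4-hydroxy-3-methylidene-2-(tosyloxymethyl)butyl]-2-methoxyphenyl pivalate | O[C@@H](c1ccc(O[Si](C)(C)C(C)(C)C)c(OC)c1)C(=C)[C@H](COS(=O)(=O)c1ccc(C)cc1)Cc1ccc(OC)c(OC(=O)C(C)(C)C)c1
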